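All runs stem from a simulated flask from invented constants; scatter was added.

The amounts first: in the grey flask the substrate, charged at 0.10 M against 2 equiv of coupling partner, is the limiting reagent of the coupling, and it stands free, as target or as homo dimer, these forms adding up to its charge. The protic impurity can take 1.00% of the coupling partner, hardly any, so I leave it out and read the violet run, with 3 mM of impurity, as a longer view of the grey flask.

all flasks: substrate 0.10 M

|  | coupling partner | protic impurity | remark | time |
|---|---|---|---|---|
| grey | 2 equiv | 2 mM | the very flask that is asked about, followed so far |  |
| violet | 2 equiv | 3 mM | run made earlier |  |
| flask | 2.00 equiv | 2.00 mM |  | 25 h |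

| run | time / h | target / % |
|---|---|---|
| grey | 3.00 | 36.6 |
| grey | 6.00 | 30.5 |
| grey | 10.0 | 33.0 |
| grey | 12.0 | 29.3 |
| violet | 2.00 | 39.1 |
| violet | 6.00 | 33.6 |
| violet | 12.0 | 30.3 |
| violet | 20.0 | 24.2 |

(scatter of a reading: 1 percentage point)

- at 25 h, what has stopped the reaction, if anything has (it is still moving / forward and back rates have come level / the coupling partner has run out first / all of the substrate has reacted)
- the target standing at 25 h, as a percentage of the substrate charged

- in percentages every species weighs as the substrate in it: one homo dimer counts as two
- steps that have been proposed: coupling partner + protic impurity -> quenched reagent; substrate + coupling partner <-> target + by-product; 2 substrate -> homo dimer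
- the reaction counts as stopped when no species that holds the substrate changes by six tenths of a point or more over the second half of the time

Two times matter. The rise is short: in the violet run the target already reads 39.1% at 2.00 h. The drain is slow. If the coupling stays level and the partner stays roughly constant, the square of the target follows the free substrate, and dimerisation, second order in substrate, makes its inverse grow roughly evenly with time. So I take the inverse square of the target to grow roughly evenly too. The violet readings at 2.00 h and 20.0 h give 11.2 h for the time in which that inverse square doubles from its value at the first of them, the drain time. Because the drain time is longer than the 2.00 h by which the target has risen, by a factor of 5.60, I expect the coupling to keep up.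

Carried from the first violet reading to 25 h, this gives me 22.4% in the grey flask, with a fall of 5.7 percentage points over the last 12.5 h, which passes the mark, so I expect it still moving.

The forecast, a separate judgement, says 22.5% and it is still moving, holding that “Target then tracks roughly the square root of the remaining substrate”.

The grey flask gives 24.1% at 25.0 h, and the answer on what stopped it is: it is still moving.

    coupling partner + protic impurity → quenched reagent (k = 17.9 M⁻¹ min⁻¹)
    substrate + coupling partner ⇌ target + by-product (K = 0.240, k = 0.0611 M⁻¹ min⁻¹)
    2 substrate → homo dimer (k = 0.0293 M⁻¹ min⁻¹)

At that time the homo dimer in the grey flask holds 62.5% of the substrate charged, while the step that quenches the partner makes no difference to the target. My figure from the drain time lies 1.7 points below the flask. Used once more, for the same flask read at 4.0 d, the drain time gives 12.8%, and that flask holds 15.3%.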